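## Retrosynthetic overview
1. Tsangin C ⇒ terminal alkyne ester. C≡CH is the latent acetyl group, and Markovnikov hydration comes last under neutral conditions because the β-aroyloxy ketone eliminates with base.
2. Ester C–O ⇒ anti-homopropargylic alcohol + 3,4,5-trimethoxybenzoyl chloride.
3. C≡CH ⇒ (Z)-enol carbamate by loss of carbamate. Together with line 1 this moves the oxygen function from C1 to C2.
4. Key C3–C4 bond ⇒ 3,4,5-trimethoxybenzaldehyde + metallated (E)-crotyl carbamate, a chiral homoenolate equivalent ((+)-sparteine, then Ti). Both stereocentres are set here.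
5. No ring is formed; both arene rings are bought intact.

Assumption: (E)-crotyl alcohol (E ≥ 95 %) and (+)-sparteine are bought, and the ligand is recovered unchanged by acid–base extraction.

## Route

Step 1
Reactants: 1 (E)-but-2-en-1-ol
Product: 2 (E)-but-2-en-1-yl N,N-diisopropylcarbamate
Conditions: iPr2NCOCl (1.1 equiv), pyridine, 90 °C, 16 h
Reagents that add atoms: N,N-diisopropylcarbamoyl chloride, CC(C)N(C(C)C)C(=O)Cl
Why: O-carbamoylation of a primary allylic alcohol by nucleophilic acyl substitution installs the hindered, base-stable directing group needed for allylic lithiation, and no stereocentre is formed.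

Step 2
Reactants: 2 (E)-but-2-en-1-yl N,N-diisopropylcarbamate; 3 3,4,5-trimethoxybenzaldehyde
Product: 7 (1Z,3R,4R)-4-hydroxy-3-methyl-4-(3,4,5-trimethoxyphenyl)but-1-en-1-yl N,N-diisopropylcarbamate, via lithiated crotyl carbamate 4 (not isolated), via crotyltitanium triisopropoxide 5 (not isolated), via titanium homoaldolate 6 (not isolated)
Conditions: n-BuLi (1.1 equiv), (+)-sparteine (1.1 equiv), pentane/cyclohexane, −70 °C, 3 h; Ti(OiPr)4 (3 equiv), −70 °C; 3 in THF, −70 °C → rt; aq. HCl
Reagents that add atoms: none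
Why: Hoppe asymmetric homoaldol reaction: the lithiated carbamate is a chiral homoenolate (d3) equivalent whose (R)-epimer crystallises selectively as the (+)-sparteine complex, Li-to-Ti exchange with inversion gives configurationally stable (S)-5, and 5 attacks the aldehyde carbon through its γ-carbon in a closed chair transition state (suprafacial SE2′, aryl equatorial, carbamoyloxy axial), so two carbons that are both acceptor sites in the parent enal and aldehyde are joined while the (E)-crotyl geometry and the C1 configuration are translated into the anti (3R,4R) pair and the (Z)-enol carbamate.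

Step 3
Reactants: 7 (1Z,3R,4R)-4-hydroxy-3-methyl-4-(3,4,5-trimethoxyphenyl)but-1-en-1-yl N,N-diisopropylcarbamate
Product: 10 (1R,2R)-2-methyl-1-(3,4,5-trimethoxyphenyl)but-3-yn-1-ol, via C1-lithiated enol carbamate alkoxide 8 (not isolated), via dilithio alkynolate 9 (not isolated)
Conditions: t-BuLi (3.3 equiv), Et2O/THF, −78 → 0 °C; 1 M HCl, 0 °C
Reagents that add atoms: none
Why: Carbamate-directed vinylic lithiation at C1, then loss of lithium carbamate with a 1,2-hydride shift (Fritsch–Buttenberg–Wiechell-type elimination), gives the terminal alkyne, with the first equivalent of base masking the OH as its alkoxide and the third taken up by the acetylide, and neither stereocentre is touched.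

Step 4
Reactants: 10 (1R,2R)-2-methyl-1-(3,4,5-trimethoxyphenyl)but-3-yn-1-ol; 11 3,4,5-trimethoxybenzoyl chloride
Product: 12 (1R,2R)-2-methyl-1-(3,4,5-trimethoxyphenyl)but-3-yn-1-yl 3,4,5-trimethoxybenzoate
Conditions: Et3N (2 equiv), DMAP (10 mol %), CH2Cl2, 0 °C → rt
Reagents that add atoms: none
Why: DMAP-catalysed acylation of the secondary alcohol leaves the C–O bond at the stereocentre intact (retention), and it is run before the ketone exists so that amine base never meets an elimination-prone β-aroyloxy ketone.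

Step 5
Reactants: 12 (1R,2R)-2-methyl-1-(3,4,5-trimethoxyphenyl)but-3-yn-1-yl 3,4,5-trimethoxybenzoate
Product: 13 Tsangin C
Conditions: (Ph3P)AuNTf2 (2 mol %), H2O (10 equiv), 1,4-dioxane, rt → 40 °C
Reagents that add atoms: water, O
Why: Markovnikov alkyne hydration catalysed by monovalent gold is steered to C2 by 6-exo-dig participation of the ester carbonyl, whose hemi-orthoester collapses back to the benzylic ester and the methyl ketone, and the neutral medium avoids C3 epimerisation and E1cB loss of the benzoate, so both stereocentres are carried over (the C3 descriptor changes from R to S only because the priorities change).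

## Compound list
1 | (E)-but-2-en-1-ol (crotyl alcohol) | C/C=C/CO | starting material
2 | (E)-but-2-en-1-yl N,N-diisopropylcarbamate | C/C=C/COC(=O)N(C(C)C)C(C)C | intermediate
3 | 3,4,5-trimethoxybenzaldehyde | COc1cc(C=O)cc(OC)c1OC | starting material
4 | (1R,2E)-1-(N,N-diisopropylcarbamoyloxy)but-2-en-1-yllithium, crystallising as its (+)-sparteine complex (SMILES without ligand) | C/C=C/[C@@H]([Li])OC(=O)N(C(C)C)C(C)C | intermediate
5 | (1S,2E)-1-(N,N-diisopropylcarbamoyloxy)but-2-en-1-yltitanium triisopropoxide | C/C=C/[C@H]([Ti](OC(C)C)(OC(C)C)OC(C)C)OC(=O)N(C(C)C)C(C)C | intermediate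
6 | triisopropoxytitanium alkoxide of 7 | CC(C)O[Ti](OC(C)C)(OC(C)C)O[C@@H](c1cc(OC)c(OC)c(OC)c1)[C@H](C)/C=C\OC(=O)N(C(C)C)C(C)C | intermediate
7 | (1Z,3R,4R)-4-hydroxy-3-methyl-4-(3,4,5-trimethoxyphenyl)but-1-en-1-yl N,N-diisopropylcarbamate | O[C@@H](c1cc(OC)c(OC)c(OC)c1)[C@H](C)/C=C\OC(=O)N(C(C)C)C(C)C | intermediate
8 | lithium alkoxide of 7, lithiated at the vinylic carbon C1 | [Li]O[C@@H](c1cc(OC)c(OC)c(OC)c1)[C@H](C)/C=C(/[Li])OC(=O)N(C(C)C)C(C)C | intermediate
9 | dilithium salt (alkoxide, acetylide) of 10 | [Li]O[C@@H](c1cc(OC)c(OC)c(OC)c1)[C@H](C)C#C[Li] | intermediate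
10 | (1R,2R)-2-methyl-1-(3,4,5-trimethoxyphenyl)but-3-yn-1-ol | O[C@@H](c1cc(OC)c(OC)c(OC)c1)[C@H](C)C#C | intermediate
11 | 3,4,5-trimethoxybenzoyl chloride | COc1cc(C(=O)Cl)cc(OC)c1OC | starting material
12 | (1R,2R)-2-methyl-1-(3,4,5-trimethoxyphenyl)but-3-yn-1-yl 3,4,5-trimethoxybenzoate | COc1cc(C(=O)O[C@@H](c2cc(OC)c(OC)c(OC)c2)[C@H](C)C#C)cc(OC)c1OC | intermediate
13 | Tsangin C, (1R,2S)-2-methyl-3-oxo-1-(3,4,5-trimethoxyphenyl)butyl 3,4,5-trimethoxybenzoate | COc1cc(C(=O)O[C@@H](c2cc(OC)c(OC)c(OC)c2)[C@H](C)C(C)=O)cc(OC)c1OC | target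

## Step count and risks
Total step count: 5. Longest linear sequence: 5 (1 → 2 → 7 → 10 → 12 → 13).

**Risk 1, step 2.**
- The crystallisation-driven resolution of 4 is sensitive to solvent, temperature and the E-purity of 2.
- Aldehyde 3 is poorly soluble in hydrocarbons, so the ee may erode.
- The fallback sets out from 3 and comes back at 10.
- Bought (S)-but-3-yn-2-ol is mesylated (MsCl, Et3N, CH2Cl2, −78 °C) to (S)-but-3-yn-2-yl methanesulfonate F1.
- Pd(OAc)2/PPh3 (5 mol % each) and Et2Zn (3 equiv) in THF at −20 °C then act on F1. Anti SN2′ attack of zerovalent palladium and Pd-to-Zn exchange turn this electrophile into the nucleophilic (M)-buta-1,2-dien-1-yl(ethyl)zinc F2.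
- F2 adds to 3 through a cyclic SE2′ transition state, with net inversion at the former mesylate carbon, to give anti-10.
- The anti:syn ratio with an aromatic aldehyde is expected to be lower, and the minor isomer is removed by chromatography.

**Risk 2, step 3.**
- On the free alkoxide, ring lithiation next to a methoxy group or 1,2-migration of the carbamoyl group may compete with alkyne formation.
- The fallback sets out from 7 and comes back at 10.
- TBSOTf/2,6-lutidine gives (1Z,3R,4R)-4-(tert-butyldimethylsilyloxy)-3-methyl-4-(3,4,5-trimethoxyphenyl)but-1-en-1-yl N,N-diisopropylcarbamate F3.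
- Only 2.2 equiv of t-BuLi (−78 → −20 °C) are then needed to reach tert-butyl(dimethyl){[(1R,2R)-2-methyl-1-(3,4,5-trimethoxyphenyl)but-3-yn-1-yl]oxy}silane F4.
- TBAF in THF releases 10.

**Risk 3, step 5.**
- The electron-rich ring may add to the gold-activated alkyne (hydroarylation to a dihydronaphthalene).
- The benzylic ester may ionise.
- The fallback sets out from 12 and comes back at 13.
- Semihydrogenation (Pd/CaCO3 poisoned with Pb(OAc)2, quinoline, H2 1 atm, EtOAc) gives (1R,2R)-2-methyl-1-(3,4,5-trimethoxyphenyl)but-3-en-1-yl 3,4,5-trimethoxybenzoate F5.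
- Tsuji–Wacker oxidation (PdCl2 10 mol %, CuCl 1 equiv, O2, DMF/H2O, rt) converts the vinyl group into the methyl ketone under weakly acidic conditions.

## Further compounds
F1 | step 2 | (S)-but-3-yn-2-yl methanesulfonate | C#C[C@H](C)OS(C)(=O)=O
F2 | step 2 | (M)-buta-1,2-dien-1-yl(ethyl)zinc | CC([H])=[C@]=C([H])[Zn]CC
F3 | step 3 | (1Z,3R,4R)-4-(tert-butyldimethylsilyloxy)-3-methyl-4-(3,4,5-trimethoxyphenyl)but-1-en-1-yl N,N-diisopropylcarbamate | CC(C)(C)[Si](C)(C)O[C@@H](c1cc(OC)c(OC)c(OC)c1)[C@H](C)/C=C\OC(=O)N(C(C)C)C(C)C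
F4 | step 3 | tert-butyl(dimethyl){[(1R,2R)-2-methyl-1-(3,4,5-trimethoxyphenyl)but-3-yn-1-yl]oxy}silane | CC(C)(C)[Si](C)(C)O[C@@H](c1cc(OC)c(OC)c(OC)c1)[C@H](C)C#C
F5 | step 5 | (1R,2R)-2-methyl-1-(3,4,5-trimethoxyphenyl)but-3-en-1-yl 3,4,5-trimethoxybenzoate | COc1cc(C(=O)O[C@@H](c2cc(OC)c(OC)c(OC)c2)[C@H](C)C=C)cc(OC)c1OC
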